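**Retrosynthetic overview**
1. Target 20 ⇒ aldehyde 13: the pyranone ring is made last (dianion aldol, oxidation, lactonisation, O-methylation), and the enone is unmasked from a dioxolane in the final flask.
2. 13 ⇒ oxazoline 10 by the usual unmasking of a chiral oxazoline auxiliary.
3. 10 ⇒ aryl oxazoline 7 + vinyllithium 8 + MeI: the ring–side-chain bond is made by dearomatising ortho-addition of a β-acylvinyl anion equivalent (d3 reagent), and ipso-methylation sets the quaternary centre in the same flask.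
4. 8 ⇒ vinyl iodide 4 ⇒ pent-3-yn-2-one 1; 7 ⇒ 3,5-dimethylbenzonitrile 5 + (R)-tert-leucinol 6.
5. Ring order: the carbocycle is the purchased benzene ring; oxazoline (step 3, removed in step 5); cyclohexadiene by dearomatisation (step 4); pyranone (step 8).

Assumption: the facial sense in step 4 follows the N–Li delivery model (attack anti to the C4 tert-butyl group), which calls for the (R)-amino alcohol; if experiment shows the opposite sense, (S)-tert-leucinol is used and nothing else changes.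

**Route**

Step 1
Reactants: 1 pent-3-yn-2-one
Product: 2 2-methyl-2-(prop-1-yn-1-yl)-1,3-dioxolane
Conditions: ethane-1,2-diol, p-TsOH (cat.), benzene, reflux, Dean–Stark
Reagents that add atoms: ethane-1,2-diol, OCCO
Why: Acid-catalysed ketalisation with azeotropic removal of water masks the ynone carbonyl, so that the vinyllithium made later is a β-acylvinyl anion equivalent; no stereocentre is formed.

Step 2
Reactants: 2 2-methyl-2-(prop-1-yn-1-yl)-1,3-dioxolane
Product: 4 2-[(1E)-2-iodoprop-1-en-1-yl]-2-methyl-1,3-dioxolane, via vinylzirconocene chloride 3 (not isolated)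
Conditions: Cp2Zr(H)Cl (1.5 equiv), THF, rt → 40 °C; then I2, 0 °C
Reagents that add atoms: iodine, II
Why: Hydrozirconation is a syn addition that places zirconium on the methyl-bearing alkyne carbon (the other carbon is shielded by the quaternary ketal carbon), and iodinolysis goes with retention, which fixes the alkene geometry that becomes the (2E)-enone of the target.

Step 3
Reactants: 5 3,5-dimethylbenzonitrile, 6 (2R)-2-amino-3,3-dimethylbutan-1-ol
Product: 7 (4R)-4-tert-butyl-2-(3,5-dimethylphenyl)-4,5-dihydro-1,3-oxazole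
Conditions: ZnCl2 (5 mol %), PhCl, reflux
Reagents that add atoms: none
Why: ZnCl2-catalysed condensation of a nitrile with a 1,2-amino alcohol (Witte–Seeliger oxazoline synthesis) proceeds with loss of NH3 and leaves the amino alcohol stereocentre untouched.

Step 4
Reactants: 4 2-[(1E)-2-iodoprop-1-en-1-yl]-2-methyl-1,3-dioxolane, 7 (4R)-4-tert-butyl-2-(3,5-dimethylphenyl)-4,5-dihydro-1,3-oxazole
Product: 10 (4R)-4-tert-butyl-2-{(1S,6S)-1,3,5-trimethyl-6-[(E)-1-(2-methyl-1,3-dioxolan-2-yl)prop-1-en-2-yl]cyclohexa-2,4-dien-1-yl}-4,5-dihydro-1,3-oxazole, via vinyllithium 8 (not isolated), via lithium azaenolate 9 (not isolated)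
Conditions: 4, t-BuLi (2 equiv), Et2O, −78 °C; then 7, THF, DMPU, −78 → −30 °C; then MeI, −78 °C → rt
Reagents that add atoms: iodomethane, CI
Why: Proposed new method: a Meyers-type tandem conjugate addition–alkylation run on a simple benzene ring with a β-acylvinyl anion equivalent, in which N–Li coordination delivers the vinyl group to the ortho carbon from the face opposite the tert-butyl group to give the dearomatised azaenolate 9, and MeI then alkylates the ipso carbon anti to the new vinyl group, so that side chain and oxazoline (the future pyranone) end up cis and both stereocentres (1S,6S) are set in one flask; the closest known reaction type is the organolithium addition–methylation of chiral naphthyl oxazolines and its polar-cosolvent-promoted extension to phenyl oxazolines with secondary alkyllithiums, and the main competitor is ortho-lithiation.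

Step 5
Reactants: 10 (4R)-4-tert-butyl-2-{(1S,6S)-1,3,5-trimethyl-6-[(E)-1-(2-methyl-1,3-dioxolan-2-yl)prop-1-en-2-yl]cyclohexa-2,4-dien-1-yl}-4,5-dihydro-1,3-oxazole
Product: 13 (1S,6S)-1,3,5-trimethyl-6-[(E)-1-(2-methyl-1,3-dioxolan-2-yl)prop-1-en-2-yl]cyclohexa-2,4-diene-1-carbaldehyde, via N-methyloxazolinium triflate 11 (not isolated), via N-methyloxazolidine 12 (not isolated)
Conditions: MeOTf, CH2Cl2, 0 °C → rt; NaBH4, THF/MeOH, 0 °C; oxalic acid, THF/H2O, 0 °C → rt
Reagents that add atoms: water, O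
Why: The standard unmasking of Meyers oxazolines (N-methylation, hydride reduction to the N,O-aminal, mild acid hydrolysis) frees an aldehyde that has no α-hydrogen and cannot epimerise, and the N,O-aminal should hydrolyse much faster than the 1,3-dioxolane at this pH.

Step 6
Reactants: 13 (1S,6S)-1,3,5-trimethyl-6-[(E)-1-(2-methyl-1,3-dioxolan-2-yl)prop-1-en-2-yl]cyclohexa-2,4-diene-1-carbaldehyde, 14 methyl 2-methyl-3-oxopentanoate
Product: 16 methyl 5-hydroxy-2,4-dimethyl-3-oxo-5-{(1S,6S)-1,3,5-trimethyl-6-[(E)-1-(2-methyl-1,3-dioxolan-2-yl)prop-1-en-2-yl]cyclohexa-2,4-dien-1-yl}pentanoate, via keto ester dianion 15 (not isolated)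
Conditions: 14, NaH, THF, 0 °C; n-BuLi, 0 °C; then 13, −78 °C; NH4Cl (aq)
Reagents that add atoms: none
Why: Aldol addition of the γ-carbon of the β-keto ester dianion (Weiler dianion) to the non-enolisable aldehyde delivers the whole pyranone chain, and the three new centres form as a mixture that is erased in steps 7 and 8.

Step 7
Reactants: 16 methyl 5-hydroxy-2,4-dimethyl-3-oxo-5-{(1S,6S)-1,3,5-trimethyl-6-[(E)-1-(2-methyl-1,3-dioxolan-2-yl)prop-1-en-2-yl]cyclohexa-2,4-dien-1-yl}pentanoate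
Product: 17 methyl 2,4-dimethyl-3,5-dioxo-5-{(1S,6S)-1,3,5-trimethyl-6-[(E)-1-(2-methyl-1,3-dioxolan-2-yl)prop-1-en-2-yl]cyclohexa-2,4-dien-1-yl}pentanoate
Conditions: DMP, NaHCO3, CH2Cl2, rt
Reagents that add atoms: none
Why: Dess–Martin oxidation converts the β-hydroxy ketone into the β,δ-diketo ester under buffered conditions that leave the ketal and the diene alone.

Step 8
Reactants: 17 methyl 2,4-dimethyl-3,5-dioxo-5-{(1S,6S)-1,3,5-trimethyl-6-[(E)-1-(2-methyl-1,3-dioxolan-2-yl)prop-1-en-2-yl]cyclohexa-2,4-dien-1-yl}pentanoate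
Product: 18 4-hydroxy-3,5-dimethyl-6-{(1S,6S)-1,3,5-trimethyl-6-[(E)-1-(2-methyl-1,3-dioxolan-2-yl)prop-1-en-2-yl]cyclohexa-2,4-dien-1-yl}-2H-pyran-2-one
Conditions: DBU, toluene, rt → 60 °C
Reagents that add atoms: none
Why: DBU-mediated lactonisation (O-acylation of the δ-enolate by the methyl ester) closes the 4-hydroxy-2-pyranone, and because the enone is still masked the ring stereocentres carry no base-labile hydrogen.

Step 9
Reactants: 18 4-hydroxy-3,5-dimethyl-6-{(1S,6S)-1,3,5-trimethyl-6-[(E)-1-(2-methyl-1,3-dioxolan-2-yl)prop-1-en-2-yl]cyclohexa-2,4-dien-1-yl}-2H-pyran-2-one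
Product: 20 2-methoxy-3,5-dimethyl-6-{(1S,6S)-1,3,5-trimethyl-6-[(2E)-4-oxopent-2-en-2-yl]cyclohexa-2,4-dien-1-yl}-4H-pyran-4-one, via dioxolane-protected pyranone 19 (not isolated)
Conditions: MeOTf, CH2Cl2, rt; then 1 M HCl, THF, rt; NaHCO3 work-up
Reagents that add atoms: methyl trifluoromethanesulfonate, COS(=O)(=O)C(F)(F)F; water, O
Why: O-methylation of the 4-hydroxy-2-pyranone with a hard methylating agent occurs at the ring carbonyl oxygen and gives the α-methoxy-γ-pyranone after proton loss, and the acid then hydrolyses the allylic dioxolane (ketal hydrolysis) to the (E)-enone without touching the two ring stereocentres.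

**Compound list**
1 | pent-3-yn-2-one | CC#CC(C)=O | starting material
2 | 2-methyl-2-(prop-1-yn-1-yl)-1,3-dioxolane | CC#CC1(C)OCCO1 | intermediate
3 | chlorobis(cyclopentadienyl)[(E)-1-(2-methyl-1,3-dioxolan-2-yl)prop-1-en-2-yl]zirconium (Zr trans to the dioxolane carbon; cyclopentadienyl drawn σ-bonded) | C/C(=C\C1(C)OCCO1)[Zr](Cl)(C2C=CC=C2)C3C=CC=C3 | intermediate
4 | 2-[(1E)-2-iodoprop-1-en-1-yl]-2-methyl-1,3-dioxolane | C/C(I)=C\C1(C)OCCO1 | intermediate
5 | 3,5-dimethylbenzonitrile | Cc1cc(C)cc(C#N)c1 | starting material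
6 | (2R)-2-amino-3,3-dimethylbutan-1-ol ((R)-tert-leucinol) | CC(C)(C)[C@@H](N)CO | starting material
7 | (4R)-4-tert-butyl-2-(3,5-dimethylphenyl)-4,5-dihydro-1,3-oxazole | CC(C)(C)[C@@H]1COC(=N1)c2cc(C)cc(C)c2 | intermediate
8 | [1-(2-methyl-1,3-dioxolan-2-yl)prop-1-en-2-yl]lithium, Li trans to the dioxolane carbon (same geometry as 4) | [Li]/C(C)=C/C1(C)OCCO1 | intermediate
9 | lithium (4R)-4-tert-butyl-2-{(6S)-3,5-dimethyl-6-[(E)-1-(2-methyl-1,3-dioxolan-2-yl)prop-1-en-2-yl]cyclohexa-2,4-dien-1-ylidene}-1,3-oxazolidin-3-ide | CC(C)(C)[C@@H]1COC(=C2C=C(C)C=C(C)[C@H]2/C(C)=C/C3(C)OCCO3)N1[Li] | intermediate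
10 | (4R)-4-tert-butyl-2-{(1S,6S)-1,3,5-trimethyl-6-[(E)-1-(2-methyl-1,3-dioxolan-2-yl)prop-1-en-2-yl]cyclohexa-2,4-dien-1-yl}-4,5-dihydro-1,3-oxazole (oxazoline and side chain cis, C1-methyl trans to the side chain) | CC(C)(C)[C@@H]1COC(=N1)[C@@]2(C)C=C(C)C=C(C)[C@H]2/C(C)=C/C3(C)OCCO3 | intermediate
11 | (4R)-4-tert-butyl-3-methyl-2-{(1S,6S)-1,3,5-trimethyl-6-[(E)-1-(2-methyl-1,3-dioxolan-2-yl)prop-1-en-2-yl]cyclohexa-2,4-dien-1-yl}-4,5-dihydro-1,3-oxazol-3-ium trifluoromethanesulfonate | CC(C)(C)[C@@H]1COC(=[N+]1C)[C@@]2(C)C=C(C)C=C(C)[C@H]2/C(C)=C/C3(C)OCCO3.[O-]S(=O)(=O)C(F)(F)F | intermediate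
12 | (4R)-4-tert-butyl-3-methyl-2-{(1S,6S)-1,3,5-trimethyl-6-[(E)-1-(2-methyl-1,3-dioxolan-2-yl)prop-1-en-2-yl]cyclohexa-2,4-dien-1-yl}-1,3-oxazolidine (C-2 epimers) | CC(C)(C)[C@@H]1COC(N1C)[C@@]2(C)C=C(C)C=C(C)[C@H]2/C(C)=C/C3(C)OCCO3 | intermediate
13 | (1S,6S)-1,3,5-trimethyl-6-[(E)-1-(2-methyl-1,3-dioxolan-2-yl)prop-1-en-2-yl]cyclohexa-2,4-diene-1-carbaldehyde | O=C[C@@]1(C)C=C(C)C=C(C)[C@H]1/C(C)=C/C2(C)OCCO2 | intermediate
14 | methyl 2-methyl-3-oxopentanoate | CCC(=O)C(C)C(=O)OC | starting material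
15 | lithium sodium dianion of methyl 2-methyl-3-oxopentanoate (deprotonated at C-2 and C-4) | C[CH-]C(=O)[C-](C)C(=O)OC.[Na+].[Li+] | intermediate
16 | methyl 5-hydroxy-2,4-dimethyl-3-oxo-5-{(1S,6S)-1,3,5-trimethyl-6-[(E)-1-(2-methyl-1,3-dioxolan-2-yl)prop-1-en-2-yl]cyclohexa-2,4-dien-1-yl}pentanoate (mixture at C-2, C-4, C-5) | COC(=O)C(C)C(=O)C(C)C(O)[C@@]1(C)C=C(C)C=C(C)[C@H]1/C(C)=C/C2(C)OCCO2 | intermediate
17 | methyl 2,4-dimethyl-3,5-dioxo-5-{(1S,6S)-1,3,5-trimethyl-6-[(E)-1-(2-methyl-1,3-dioxolan-2-yl)prop-1-en-2-yl]cyclohexa-2,4-dien-1-yl}pentanoate (mixture at C-2, C-4 and of enol forms) | COC(=O)C(C)C(=O)C(C)C(=O)[C@@]1(C)C=C(C)C=C(C)[C@H]1/C(C)=C/C2(C)OCCO2 | intermediate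
18 | 4-hydroxy-3,5-dimethyl-6-{(1S,6S)-1,3,5-trimethyl-6-[(E)-1-(2-methyl-1,3-dioxolan-2-yl)prop-1-en-2-yl]cyclohexa-2,4-dien-1-yl}-2H-pyran-2-one | O=c1oc([C@@]2(C)C=C(C)C=C(C)[C@H]2/C(C)=C/C3(C)OCCO3)c(C)c(O)c1C | intermediate
19 | 2-methoxy-3,5-dimethyl-6-{(1S,6S)-1,3,5-trimethyl-6-[(E)-1-(2-methyl-1,3-dioxolan-2-yl)prop-1-en-2-yl]cyclohexa-2,4-dien-1-yl}-4H-pyran-4-one | COc1oc([C@@]2(C)C=C(C)C=C(C)[C@H]2/C(C)=C/C3(C)OCCO3)c(C)c(=O)c1C | intermediate
20 | 2-methoxy-3,5-dimethyl-6-{(1S,6S)-1,3,5-trimethyl-6-[(2E)-4-oxopent-2-en-2-yl]cyclohexa-2,4-dien-1-yl}-4H-pyran-4-one | COc1oc([C@@]2(C)C=C(C)C=C(C)[C@H]2/C(C)=C/C(C)=O)c(C)c(=O)c1C | target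

**Step count**
Total: 9 steps. Longest linear sequence: 8 steps (1, 2, 4, 5, 6, 7, 8, 9); the arene branch (3, 4, 5, 6, 7, 8, 9) is 7.

**Steps most likely to fail, with fallbacks**

Step 4 (dearomatising addition–methylation; risks are ortho-lithiation of 7 and too low a reactivity of the unactivated, dimethyl-substituted ring). The fallback sets out from 7 and comes back at 10. 7 is heated with Cr(CO)6 (Bu2O/THF, reflux) to give the tricarbonylchromium arene complex F1. Its ring is electrophilic enough for 8 to add ortho to the oxazoline at −78 °C, on the face away from the metal and at the ortho carbon chosen by the auxiliary. The anionic cyclohexadienyl complex is protonated with CF3CO2H at −78 °C and the metal is removed under CO, giving the dihydroarene oxazoline F2 (C-5 epimers and double-bond isomers, which all converge). LiN(iPr)2 in THF/DMPU then regenerates azaenolate 9 from F2, and MeI gives 10. The approach changes from direct addition to a free arene to stoichiometric π-activation, with vinylation and methylation in separate operations.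

Step 8 (lactonisation at a ketone flanked by the quaternary carbon). The fallback sets out from 17 and comes back at 19. PPh3/CCl4 in THF at rt closes the β,δ-diketo ester by dehydration through the ester carbonyl oxygen, so the ester OMe is kept and the α-methoxy-γ-pyranone 19 forms directly; this makes no new compound (F0). It bypasses 18 and with it the regiochemical question of the O-methylation. 19 is then hydrolysed with 1 M HCl/THF as in step 9.

Step 6 (dianion aldol at a neopentyl aldehyde next to a bulky alkenyl group; slow addition and retro-aldol on work-up). The fallback sets out from 13 and comes back at 17. EtMgBr (THF, −78 °C) adds to 13 to give the secondary alcohol F3, and DMP oxidises it to the ethyl ketone F4. The enolate of F4 (LiN(SiMe3)2, THF, −78 °C, then MgBr2·OEt2) is C-acylated with methyl 3-chloro-2-methyl-3-oxopropanoate to give 17. The chain is thus built by Grignard addition and Claisen-type acylation instead of one aldol, and 16 is bypassed.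

**Further compounds**
F1 | step 4 | tricarbonyl[η6-(4R)-4-tert-butyl-2-(3,5-dimethylphenyl)-4,5-dihydro-1,3-oxazole]chromium | CC(C)(C)[C@@H]1COC(=N1)c2cc(C)cc(C)c2.[Cr].[C-]#[O+].[C-]#[O+].[C-]#[O+]
F2 | step 4 | (4R)-4-tert-butyl-2-{(6S)-3,5-dimethyl-6-[(E)-1-(2-methyl-1,3-dioxolan-2-yl)prop-1-en-2-yl]cyclohexa-1,3-dien-1-yl}-4,5-dihydro-1,3-oxazole (C-5 epimers) | CC(C)(C)[C@@H]1COC(=N1)C2=CC(C)=CC(C)[C@H]2/C(C)=C/C3(C)OCCO3
F0 | step 8 | none | none
F3 | step 6 | 1-{(1S,6S)-1,3,5-trimethyl-6-[(E)-1-(2-methyl-1,3-dioxolan-2-yl)prop-1-en-2-yl]cyclohexa-2,4-dien-1-yl}propan-1-ol (carbinol epimers) | CCC(O)[C@@]1(C)C=C(C)C=C(C)[C@H]1/C(C)=C/C2(C)OCCO2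
F4 | step 6 | 1-{(1S,6S)-1,3,5-trimethyl-6-[(E)-1-(2-methyl-1,3-dioxolan-2-yl)prop-1-en-2-yl]cyclohexa-2,4-dien-1-yl}propan-1-one | CCC(=O)[C@@]1(C)C=C(C)C=C(C)[C@H]1/C(C)=C/C2(C)OCCO2
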